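The whole plan depends on cutting the unactivated C3–C4 methylene–methylene bond of the tridecane chain (C1 benzylic CH2, C2 acetoxy carbon, C8 ketone). C3 is the primary carbon next to the C2–O stereocentre and maps onto an epichlorohydrin-derived β-acetoxy iodide. C4 lies δ to the C8 carbonyl and maps onto the alkene terminus of dec-1-en-5-one. A nickel hydride-catalysed reductive hydroalkylation reverses the polarity of that terminus in situ. It joins the halves in one operation, with ketone and acetate unprotected and no preformed organometallic. The precursor pair is thus an alkyl iodide and a plain olefin. The phenol oxygen enters the benzene ring last, at its only unhindered C–H, by borylation/oxidation.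

Key step: step 4

Assumption: the Grignard solutions 1 and 8, (S)-epichlorohydrin 2 and acid chloride 7 are taken as purchased. The chain numbering C1 (benzylic CH2) to C13 (terminal CH3) is used throughout.

Step 1
Reactants: 1 3-methoxyphenylmagnesium bromide; 2 (S)-epichlorohydrin
Product: 4 (S)-2-(3-methoxybenzyl)oxirane, via chlorohydrin 3 (not isolated)
Conditions: CuI (10 mol %), THF, −40 to 0 °C; then aq NaOH, rt
Reagents that add atoms: none
Why: Copper-catalysed SN2 opening of the epoxide at its unsubstituted CH2, followed by intramolecular Williamson closure onto CH2Cl, never breaks the C2–O bond, so the stereocentre is taken unchanged from the chiral pool reagent 2.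

Step 2
Reactants: 4 (S)-2-(3-methoxybenzyl)oxirane
Product: 6 (S)-1-iodo-3-(3-methoxyphenyl)propan-2-yl acetate, via iodohydrin 5 (not isolated)
Conditions: LiI, AcOH, THF, rt; then Ac2O, pyridine, DMAP (cat.), 0 °C to rt, dark
Reagents that add atoms: lithium iodide [Li+].[I-]; acetic anhydride CC(=O)OC(C)=O
Why: Acid-buffered halohydrin formation is an SN2 opening of the terminal epoxide by iodide at the unhindered CH2, which leaves C2–O and its configuration intact, and DMAP-catalysed acetylation then caps the secondary alcohol faster than it can reclose.

Step 3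
Reactants: 7 pent-4-enoyl chloride; 8 pentylmagnesium bromide
Product: 9 dec-1-en-5-one
Conditions: Fe(acac)3 (3 mol %), THF, −78 °C
Reagents that add atoms: none
Why: The iron-catalysed cross-coupling of an acid chloride with a Grignard reagent is far faster than addition of the Grignard reagent to the ketone formed, so the reaction should stop at 9 with the isolated terminal alkene untouched.

Step 4
Reactants: 6 (S)-1-iodo-3-(3-methoxyphenyl)propan-2-yl acetate; 9 dec-1-en-5-one
Product: 10 (R)-1-(3-methoxyphenyl)-8-oxotridecan-2-yl acetate
Conditions: NiBr2·diglyme (10 mol %), dtbbpy (15 mol %), (EtO)2MeSiH, Na2CO3, DMAc, 25–30 °C, 9 in excess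
Reagents that add atoms: none
Why: A bipyridine-ligated Ni–H, generated from the nickel salt, the silane and carbonate, inserts into the C4=C5 double bond of 9 with nickel at the terminal C4, the resulting primary alkylnickel abstracts iodine from 6, and the C3 radical recombines with nickel so that C(sp3)–C(sp3) reductive elimination from Ni(III) forms C3–C4. The closest known reaction type is exactly this one, the nickel-catalysed reductive hydroalkylation (hydrocarbonation) of unactivated terminal olefins with primary alkyl iodides and a hydrosilane, which is known to leave ketones and esters alone. No ring is closed and no stereocentre is created: C2 only neighbours the radical carbon, its C–O bond is never broken, and the change of descriptor from S in 6 to R in 10 is a CIP priority effect. The step needs linear regioselectivity, secured by the monosubstituted alkene and by a bipyridine without ortho substituents at room temperature, which disfavours chain walking towards C8. It needs cross- over homo-coupling, secured because the partners enter through different elementary steps (olefin by hydrometalation, iodide by halogen abstraction) and 9 is used in excess. It also needs the β-acetoxy group to stay, which is helped by C3 reaching nickel only as a radical at the fast-eliminating Ni(III) stage, by the slowness of the 1,2-acyloxy shift in such radicals at this temperature and by the absence of Zn or Mn powder.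

Step 5
Reactants: 10 (R)-1-(3-methoxyphenyl)-8-oxotridecan-2-yl acetate
Product: 12 (R)-1-(3-hydroxy-5-methoxyphenyl)-8-oxotridecan-2-yl acetate, via arylboronate 11 (not isolated)
Conditions: [Ir(OMe)(cod)]2 (1.5 mol %), dtbpy (3 mol %), B2pin2, THF, 65 °C; evaporate; then Oxone, acetone/H2O, rt
Reagents that add atoms: potassium peroxymonosulfate (active part of Oxone) [K+].OOS(=O)(=O)[O-]; bis(pinacolato)diboron (boron unit of 11 only) CC1(C)OB(OC1(C)C)B1OC(C)(C)C(C)(C)O1
Why: Iridium-catalysed aromatic C–H borylation is sterically governed and should pick the ring C–H meta to both the CH2 chain and OMe, the only one without an ortho neighbour, and ipso-oxidation of C–B by peroxymonosulfate under non-basic conditions gives the phenol while the secondary acetate, the dialkyl ketone and C2 are left alone (one-pot C–H borylation/oxidation).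

Compound list
1 | 3-methoxyphenylmagnesium bromide | COc1cccc([Mg]Br)c1 | starting material
2 | (S)-epichlorohydrin | ClC[C@@H]1CO1 | starting material
3 | (S)-1-chloro-3-(3-methoxyphenyl)propan-2-ol | ClC[C@H](Cc1cccc(OC)c1)O | intermediate
4 | (S)-2-(3-methoxybenzyl)oxirane | COc1cccc(C[C@H]2CO2)c1 | intermediate
5 | (S)-1-iodo-3-(3-methoxyphenyl)propan-2-ol | IC[C@H](Cc1cccc(OC)c1)O | intermediate
6 | (S)-1-iodo-3-(3-methoxyphenyl)propan-2-yl acetate | IC[C@H](Cc1cccc(OC)c1)OC(C)=O | intermediate
7 | pent-4-enoyl chloride | C=CCCC(=O)Cl | starting material
8 | pentylmagnesium bromide | CCCCC[Mg]Br | starting material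
9 | dec-1-en-5-one | C=CCCC(=O)CCCCC | intermediate
10 | (R)-1-(3-methoxyphenyl)-8-oxotridecan-2-yl acetate | CCCCCC(=O)CCCCC[C@H](Cc1cccc(OC)c1)OC(C)=O | intermediate
11 | (R)-1-[3-methoxy-5-(4,4,5,5-tetramethyl-1,3,2-dioxaborolan-2-yl)phenyl]-8-oxotridecan-2-yl acetate | CCCCCC(=O)CCCCC[C@H](Cc1cc(OC)cc(B2OC(C)(C)C(C)(C)O2)c1)OC(C)=O | intermediate
12 | (R)-1-(3-hydroxy-5-methoxyphenyl)-8-oxotridecan-2-yl acetate | CCCCCC(=O)CCCCC[C@H](Cc1cc(O)cc(OC)c1)OC(C)=O | target

Total step count: 5. Longest linear sequence: 4 steps (1, 2, 4, 5).

Steps most likely to fail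

**Step 4.**
- What may go wrong: loss of acetate from a β-acetoxyalkylnickel species, hydrodeiodination of the iodide and nickel hydride chain walking along the olefin may outrun the cross-coupling.
- Fallback: it replaces the radical union by a polar SN2 opening and sets out from 4 and 8. Purchased 5-bromopentanoyl chloride is coupled with 8 (Fe(acac)3, THF, −78 °C) to 1-bromodecan-5-one F1. This is ketalised with ethylene glycol (TsOH, toluene, water removal) to 2-(4-bromobutyl)-2-pentyl-1,3-dioxolane F2 and turned with magnesium into the Grignard reagent F3. Copper(I)-catalysed opening of 4 at its CH2 terminus forms the same C3–C4 bond and gives the ketal alcohol F4. Acetylation (Ac2O, pyridine) gives the ketal acetate F5, and PPTS in wet acetone releases the ketone, coming back at 10.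

**Step 5.**
- What may go wrong: reduction of the C8 carbonyl by the pinacolborane formed, borylation next to the small methoxy group and over-oxidation of the electron-rich phenol may erode the last step.
- Fallback: it brings the ring oxygen in from the start and sets out from 2 and 9. Purchased 3-bromo-5-methoxyphenol is benzylated (BnBr, K2CO3, DMF) to 1-(benzyloxy)-3-bromo-5-methoxybenzene F6 and converted with magnesium into the Grignard reagent F7. This is taken through the operations of steps 1, 2 and 4, which give the chlorohydrin F8, the epoxide F9, the iodohydrin F10, the iodo acetate F11 and, with 9, the coupled benzyl ether F12. Hydrogenolysis (H2, Pd/C, EtOAc) removes only the benzyl group and comes back at 12.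

**Step 2.**
- What may go wrong: attack of iodide at the internal carbon, reclosure of the iodohydrin to the epoxide during the basic acetylation and alkylation of pyridine by the product may lower the throughput.
- Fallback: it never opens an epoxide with halide and sets out from 3. The chlorohydrin is isolated after an ammonium chloride work-up of step 1 instead of being cyclised. It is acetylated (Ac2O, pyridine) to the chloro acetate F13 and subjected to a Finkelstein exchange (NaI, butan-2-one, reflux), coming back at 6.

Further compounds
F1 | step 4 | 1-bromodecan-5-one | BrCCCCC(=O)CCCCC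
F2 | step 4 | 2-(4-bromobutyl)-2-pentyl-1,3-dioxolane | BrCCCCC1(CCCCC)OCCO1
F3 | step 4 | [4-(2-pentyl-1,3-dioxolan-2-yl)butyl]magnesium bromide | Br[Mg]CCCCC1(CCCCC)OCCO1
F4 | step 4 | (R)-1-(3-methoxyphenyl)-7-(2-pentyl-1,3-dioxolan-2-yl)heptan-2-ol | CCCCCC1(CCCCC[C@H](Cc2cccc(OC)c2)O)OCCO1
F5 | step 4 | (R)-1-(3-methoxyphenyl)-7-(2-pentyl-1,3-dioxolan-2-yl)heptan-2-yl acetate | CCCCCC1(CCCCC[C@H](Cc2cccc(OC)c2)OC(C)=O)OCCO1
F6 | step 5 | 1-(benzyloxy)-3-bromo-5-methoxybenzene | COc1cc(Br)cc(OCc2ccccc2)c1
F7 | step 5 | [3-(benzyloxy)-5-methoxyphenyl]magnesium bromide | COc1cc([Mg]Br)cc(OCc2ccccc2)c1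
F8 | step 5 | (S)-1-[3-(benzyloxy)-5-methoxyphenyl]-3-chloropropan-2-ol | ClC[C@H](Cc1cc(OC)cc(OCc2ccccc2)c1)O
F9 | step 5 | (S)-2-[3-(benzyloxy)-5-methoxybenzyl]oxirane | COc1cc(C[C@H]2CO2)cc(OCc3ccccc3)c1
F10 | step 5 | (S)-1-[3-(benzyloxy)-5-methoxyphenyl]-3-iodopropan-2-ol | IC[C@H](Cc1cc(OC)cc(OCc2ccccc2)c1)O
F11 | step 5 | (S)-1-[3-(benzyloxy)-5-methoxyphenyl]-3-iodopropan-2-yl acetate | IC[C@H](Cc1cc(OC)cc(OCc2ccccc2)c1)OC(C)=O
F12 | step 5 | (R)-1-[3-(benzyloxy)-5-methoxyphenyl]-8-oxotridecan-2-yl acetate | CCCCCC(=O)CCCCC[C@H](Cc1cc(OC)cc(OCc2ccccc2)c1)OC(C)=O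
F13 | step 2 | (S)-1-chloro-3-(3-methoxyphenyl)propan-2-yl acetate | ClC[C@H](Cc1cccc(OC)c1)OC(C)=O
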